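The runs are calculated for an exercise, noise included.

**The ratio.** Reciprocal molarity is the unit of the number we hand over. Monday's reading at 10.0 min gives 0.968 M⁻¹ for Q, the pairing ratio: [target] divided by [starting material] squared, with one target weighing as two starting material. Wednesday's reading at 15.0 min gives 0.947 M⁻¹, with 0.63 M of protic impurity instead of 0.032 M.

| flask | starting material | protic impurity | remark | time |
|---|---|---|---|---|
| Monday's | 1 M | 0.032 M | run made earlier |  |
| Wednesday's | 1 M | 0.63 M | run made earlier |  |
| epsilon | 1.0 M | 0.0250 M |  | 30 min |
| eta | 1.0 M | 0.0500 M |  | 30 min |
| delta | 1.0 M | 0.100 M |  | 30 min |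
| alpha | 1.0 M | 0.200 M |  | 30 min |
| theta | 1.0 M | 0.400 M |  | 30 min |

| run | time / min | target / % | starting material / % |
|---|---|---|---|
| Monday's | 2.00 | 37.5 | 59.9 |
| Monday's | 5.00 | 44.9 | 49.0 |
| Monday's | 10.0 | 44.6 | 48.0 |
| Monday's | 15.0 | 43.5 | 49.3 |
| Wednesday's | 2.00 | 23.5 | 39.2 |
| Wednesday's | 5.00 | 21.0 | 27.5 |
| Wednesday's | 10.0 | 15.0 | 24.5 |
| Wednesday's | 15.0 | 11.0 | 24.1 |

(standard deviation of a reading: 0.5 percentage points)

- in percentages every species weighs as the starting material in it: one target or isomer of the product counts as two
- the numbers in the tables scatter by 0.5 percentage points (one standard deviation)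
- on the list of suspects stand: target <-> isomer of the product; 2 starting material <-> target; starting material + protic impurity -> quenched substrate
- "hardly changes" means that all values lie within two and a half points (for a concentration: within two and a half percent of the largest)

- amount of target at the end, in percent of the starting material charged for epsilon, eta, delta, alpha, theta, in this order
- the course of these numbers from the first flask to the last (falls, then rises / hardly changes / rises, then falls / rises all the way / falls all the way)

**In the flask.** We reckon with the fraction left. Protic impurity, the limiting reagent of the quench, removes starting material one for one: Wednesday's missing share at 15.0 min is 64.9%, against a charge of 63.0%. What remains is a pool shared by starting material, target and some isomer of the product, and Q splits the first two.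

**On your return.** Our own reckoning leaves a pool of 97.5% of the charge in epsilon and 60.0% in theta. Q then splits these into 49.7% and 35.5% of starting material. That gives target of 47.8% and 24.5%, with no isomer counted. Monday's unaccounted share at 15.0 min, beyond the quench, is 4.00%, so expect somewhat less.

**Hands off.** Add no protic impurity: Wednesday's flask, with 0.63 M of it, held 11.0% of target at 15.0 min, and Monday's held 43.5%. Read on time: Monday's target reads 44.9% at 5.00 min and 43.5% at 15.0 min.

**The forecast.** It gives 44.4%, 42.9%, 39.9%, 34% and 22.8%, so falls all the way: “so quenching is stoichiometric”. Its values for epsilon and theta stand below ours.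

**The flask.** The simulation gives 40.4%, 39.0%, 36.3%, 31.0% and 20.8%: falls all the way.

    target ⇌ isomer of the product (K = 3.10, k = 1.53 × 10⁻⁴ s⁻¹)
    2 starting material ⇌ target (K = 0.964 M⁻¹, k = 0.00360 M⁻¹ s⁻¹)
    starting material + protic impurity → quenched substrate (k = 0.0133 M⁻¹ s⁻¹)

**Q again.** In theta at 30.0 min, Q turns the 33.1% of starting material into 21.2% of target, and the flask holds 20.8%. In epsilon, 46.1% turns into 41.1%, and the flask holds 40.4%. The quench is the largest single effect in the fall of the row: from epsilon to theta the change is −20 percentage points, and with the quench taken away it is 0 points.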